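**Assumption:** the target has no stereocentre and no stereogenic double bond, so it is achiral and "the single enantiomer" is the compound itself. 3,4-Dihydroxy-5-methoxybenzaldehyde (5-hydroxyvanillin) is taken as a catalogue compound.

## Retrosynthetic overview

1. Target 9 comes from its bis(benzyl ether) 8 by hydrogenolysis. No ring is built at any stage; the benzene ring is carried through from 1.
2. 8 is cut between the benzylic CH2 and the neighbouring CH2. The aldehyde carbon of 2 is used as a benzylic carbanion through its N–H hydrazone 7 (carbonyl polarity reversal), and it is joined to the CH2Br carbon of 5, which already carries the stearate. Both carbons are electrophilic in their native forms.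
3. 5 comes from stearic acid 3 and 2-bromoethanol 4; 2 comes from 1 and benzyl bromide.

## Route

**Step 1**
Reactants: 1 3,4-dihydroxy-5-methoxybenzaldehyde
Product: 2 3,4-bis(benzyloxy)-5-methoxybenzaldehyde
Conditions: BnBr (2.3 equiv), K2CO3 (3 equiv), DMF, 60 °C, Ar
Reagents that add atoms: benzyl bromide, BrCc1ccccc1
Why: Williamson ether synthesis; both phenoxides are benzylated by SN2 while the aldehyde is untouched, and working under argon suppresses catecholate oxidation.

**Step 2**
Reactants: 3 octadecanoic acid (stearic acid); 4 2-bromoethanol
Product: 5 2-bromoethyl octadecanoate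
Conditions: 4 (1.5 equiv), p-TsOH·H2O (5 mol%), toluene, reflux, Dean–Stark
Reagents that add atoms: none
Why: Fischer esterification driven to completion by azeotropic removal of water; the primary bromide is stable to the acidic, non-nucleophilic medium.

**Step 3**
Reactants: 2 3,4-bis(benzyloxy)-5-methoxybenzaldehyde; 6 hydrazine monohydrate; 5 2-bromoethyl octadecanoate
Product: 8 3-[3,4-bis(benzyloxy)-5-methoxyphenyl]propyl octadecanoate, via hydrazone 7 (not isolated)
Conditions: 6 (1.2 equiv), THF, rt, 1 h, then volatiles removed in vacuo in the same flask; 5 (1.5 equiv), Ni(cod)2 (10 mol%), 4,4'-di-tert-butyl-2,2'-bipyridine (12 mol%), K3PO4 (2 equiv), THF, 60 °C, Ar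
Reagents that add atoms: none
Why: Proposed new method: the N–H hydrazone turns the former carbonyl carbon into a benzylic carbanion equivalent (carbonyl polarity reversal of the Wolff–Kishner type), so after deprotonation by K3PO4 the nickel hydrazonide (aza-allyl, C-bound tautomer) is alkylated at carbon by the 2-(acyloxy)ethyl fragment that bipyridine-ligated zerovalent nickel takes from bromide 5 by halogen abstraction and radical capture, and the resulting monoalkyl diazene loses N2 to leave the CH2–CH2 link; the closest known reaction type is the nickel-catalysed denitrogenative cross-coupling of aldehyde N–H hydrazones with aryl and unactivated alkyl halides, the untested element being the β-acyloxy group on the bromide; no stereocentre is formed.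

**Step 4**
Reactants: 8 3-[3,4-bis(benzyloxy)-5-methoxyphenyl]propyl octadecanoate
Product: 9 3-(3,4-dihydroxy-5-methoxyphenyl)propyl octadecanoate
Conditions: H2 (1 atm), 10% Pd/C, THF–EtOAc, rt; filtration and concentration under Ar
Reagents that add atoms: none
Why: Catalytic hydrogenolysis of the two benzyl aryl ethers; the alkyl ester, the aryl methyl ether and the saturated chain are inert under neutral conditions, and there is no stereocentre to disturb.

## Compound list

1 | 3,4-dihydroxy-5-methoxybenzaldehyde (5-hydroxyvanillin) | COc1cc(C=O)cc(O)c1O | starting material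
2 | 3,4-bis(benzyloxy)-5-methoxybenzaldehyde | COc1cc(C=O)cc(OCc2ccccc2)c1OCc1ccccc1 | intermediate
3 | octadecanoic acid (stearic acid) | CCCCCCCCCCCCCCCCCC(=O)O | starting material
4 | 2-bromoethanol | OCCBr | starting material
5 | 2-bromoethyl octadecanoate | CCCCCCCCCCCCCCCCCC(=O)OCCBr | intermediate
6 | hydrazine monohydrate | NN.O | starting material
7 | (E)-[3,4-bis(benzyloxy)-5-methoxybenzylidene]hydrazine (N–H hydrazone of 2, formed in the flask) | COc1cc(/C=N/N)cc(OCc2ccccc2)c1OCc1ccccc1 | intermediate
8 | 3-[3,4-bis(benzyloxy)-5-methoxyphenyl]propyl octadecanoate | CCCCCCCCCCCCCCCCCC(=O)OCCCc1cc(OC)c(OCc2ccccc2)c(OCc2ccccc2)c1 | intermediate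
9 | 3-(3,4-dihydroxy-5-methoxyphenyl)propyl octadecanoate | CCCCCCCCCCCCCCCCCC(=O)OCCCc1cc(O)c(O)c(OC)c1 | target

## Step count and risks

Total steps: 4. Longest linear sequence: 3 (1 → 2 → 8 → 9); step 2 is a one-step side branch.

**Step 3 (most likely to fail).** The nickel alkyl derived from 5 carries a β-acyloxy group and may eliminate to ethylene and stearate. The hydrazone may also be N-alkylated or condense to the azine, and any hydrazine left in the flask would attack the ester, which is why the volatiles are stripped before 5 is added. The fallback sets out from 2 and comes back to the route at 8, using a classical acyl-anion equivalent for the same bond. Compound 2 with propane-1,3-dithiol and BF3·OEt2 in CH2Cl2 gives 2-[3,4-bis(benzyloxy)-5-methoxyphenyl]-1,3-dithiane F1. n-BuLi in THF at −78 °C gives 2-lithio-2-[3,4-bis(benzyloxy)-5-methoxyphenyl]-1,3-dithiane F2. This opens ethylene oxide to lithium 2-{2-[3,4-bis(benzyloxy)-5-methoxyphenyl]-1,3-dithian-2-yl}ethoxide F3. Quenching in the same flask with stearoyl chloride gives 2-{2-[3,4-bis(benzyloxy)-5-methoxyphenyl]-1,3-dithian-2-yl}ethyl octadecanoate F4. Raney nickel (deactivated in acetone) in EtOH–THF then removes both C–S bonds and delivers 8. Any benzyl ether lost at that stage converges on 9 in step 4.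

**Step 4.** The free catechol 9 oxidises easily in air during filtration, and traces of nickel or sulfur carried forward can stall the palladium. The fallback sets out from 8 and comes back at 9 by Lewis-acid debenzylation instead of hydrogenation: BCl3 (3 equiv) and pentamethylbenzene (4 equiv) in CH2Cl2 at −78 °C, then MeOH and aqueous work-up. At this temperature the aryl methyl ether and the alkyl ester are retained. This fallback makes no new compound (F0).

**Step 2.** The acid-catalysed esterification may stall at equilibrium, or 2-bromoethanol may self-condense at reflux. The fallback sets out from 3 and comes back at 5 by forming the ester C–O bond at the alkyl carbon instead of the acyl carbon. K2CO3 in DMF converts 3 into potassium octadecanoate F5, which is alkylated with a large excess of 1,2-dibromoethane (8 equiv) at 60 °C to give 5. The excess suppresses the ethylene diester.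

## Further compounds

F1 | step 3 | 2-[3,4-bis(benzyloxy)-5-methoxyphenyl]-1,3-dithiane | COc1cc(C2SCCCS2)cc(OCc2ccccc2)c1OCc1ccccc1
F2 | step 3 | 2-lithio-2-[3,4-bis(benzyloxy)-5-methoxyphenyl]-1,3-dithiane | COc1cc(C2([Li])SCCCS2)cc(OCc2ccccc2)c1OCc1ccccc1
F3 | step 3 | lithium 2-{2-[3,4-bis(benzyloxy)-5-methoxyphenyl]-1,3-dithian-2-yl}ethoxide | COc1cc(C2(CC[O-])SCCCS2)cc(OCc2ccccc2)c1OCc1ccccc1.[Li+]
F4 | step 3 | 2-{2-[3,4-bis(benzyloxy)-5-methoxyphenyl]-1,3-dithian-2-yl}ethyl octadecanoate | CCCCCCCCCCCCCCCCCC(=O)OCCC1(c2cc(OC)c(OCc3ccccc3)c(OCc3ccccc3)c2)SCCCS1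
F0 | step 4 | none | none
F5 | step 2 | potassium octadecanoate | CCCCCCCCCCCCCCCCCC(=O)[O-].[K+]
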